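**Plan**
- Retrosynthesis: the C7–O bond of the hydroperoxide is cut first (ene reaction of a C7=C11 enone), then the two ester C–O bonds and the C3–O/C4–O bonds (osmylation of C3=C4), then C7–C11 (acetone aldol) and C4–C15 (enol triflate methylation). Last, the angular methyl is traced back through C9–C14 to a cyclopropane, whose C9–C14 and C10–C14 bonds are cut to leave a C9=C10 allylic alcohol.
- Enabling feature: methyl C14 on the ring-fusion carbon C10 lies β to the C8 ketone of ring B and anti to C5–H. This is the retron of a C9–C10–C14 cyclopropyl ketone, whose CH2 a C8 hydroxyl can place and which dissolving metal opens at C9–C14.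
- Forward order: rings A and B (C1–C10) come fused from 6-methoxy-1-tetralone by Birch reduction; the cyclopropane closes in step 6 and is opened in step 8; C15, C11–C13, the diol, the esters and the hydroperoxide follow.
- Stereochemistry: transfer hydrogenation sets C4; C5 is fixed against C4 by equilibration and separation; C5 steers the hydride that sets C8; the C8 hydroxyl delivers C14 and so sets C10; C14 then sends OsO4 (C3, C4) and singlet oxygen (C7) to the α face.

Key step: step 6

Remark: eudesmane numbering is used throughout (ring A = C1–C5, C10; ring B = C5–C10; C14 = methyl on C10; C15 = methyl on C4; C11–C13 = three-carbon unit on C7); α is the face of C5–H, β the face of C14, and all eudesmane-type intermediates have 5α-H and 10β-CH3.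

**Step 1**
Reactants: 1 6-methoxy-1-tetralone
Product: 2 (R)-6-methoxy-1,2,3,4-tetrahydronaphthalen-1-ol
Conditions: RuCl(p-cymene)[(R,R)-TsDPEN] (1 mol %), HCO2H/Et3N (5:2), 40 °C
Reagents that add atoms: none
Why: Noyori asymmetric transfer hydrogenation of an aryl ketone, in which the (R,R)-ligand series should deliver hydride to the face that gives the (R)-carbinol (the future C4) with the high enantioselectivity usual for 1-tetralones.

**Step 2**
Reactants: 2 (R)-6-methoxy-1,2,3,4-tetrahydronaphthalen-1-ol
Product: 4 (R)-6-methoxy-1,2,3,4,5,8-hexahydronaphthalen-1-ol, via lithium alkoxide 3 (not isolated)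
Conditions: Li (excess), NH3(l)/THF, −78 °C; t-BuOH, −33 °C; NH4Cl
Reagents that add atoms: none
Why: Birch reduction of the anisole ring, protonated ortho and meta to the methoxy group so that the enol ether and the tetrasubstituted ring-fusion alkene remain, while the carbinol travels as its lithium alkoxide, which suppresses benzylic C–O cleavage.

**Step 3**
Reactants: 4 (R)-6-methoxy-1,2,3,4,5,8-hexahydronaphthalen-1-ol
Product: 6 (4aR,5R)-5-hydroxy-4,4a,5,6,7,8-hexahydronaphthalen-2(3H)-one, via β,γ-unsaturated ketone 5 (not isolated)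
Conditions: (CO2H)2, THF/H2O, 0 °C; then NaOMe (cat.), MeOH, 25 °C; C5 epimers separated, minor epimer resubmitted to NaOMe/MeOH
Reagents that add atoms: water, O
Why: Enol ether hydrolysis under mild acid (which spares the allylic carbinol) followed by base-mediated conjugation through the dienolate, which also equilibrates the new C5–H centre; the epimer with the C4 hydroxyl equatorial and cis to C5–H should be favoured only modestly, but the two are diastereomers with the same (R)-C4, so separation and recycling should give one absolute configuration at C5.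

**Step 4**
Reactants: 6 (4aR,5R)-5-hydroxy-4,4a,5,6,7,8-hexahydronaphthalen-2(3H)-one
Product: 7 (4aR,5R)-5-(tert-butyldimethylsilyloxy)-4,4a,5,6,7,8-hexahydronaphthalen-2(3H)-one
Conditions: TBSCl, imidazole, DMF, 25 °C
Reagents that add atoms: tert-butyldimethylsilyl chloride, CC(C)(C)[Si](C)(C)Cl
Why: Standard silylation of a secondary alcohol with a base too weak to epimerise the γ-position C5.

**Step 5**
Reactants: 7 (4aR,5R)-5-(tert-butyldimethylsilyloxy)-4,4a,5,6,7,8-hexahydronaphthalen-2(3H)-one
Product: 8 (2S,4aR,5R)-5-(tert-butyldimethylsilyloxy)-2,3,4,4a,5,6,7,8-octahydronaphthalen-2-ol (8β-OH, 5α-H, 4α-OSi, C9=C10)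
Conditions: LiBH(s-Bu)3, THF, −78 °C; then NaOH, H2O2, 0 °C
Reagents that add atoms: none
Why: 1,2-reduction of a β,β-disubstituted cyclohexenone with a bulky trialkylborohydride (L-Selectride), which should attack along the equatorial trajectory from the side of the axial C5–H and so give the pseudoaxial C8 carbinol on the opposite (β) face, as in the reduction of steroidal 4-en-3-ones to their axial allylic alcohols.

**Step 6**
Reactants: 8 (2S,4aR,5R)-5-(tert-butyldimethylsilyloxy)-2,3,4,4a,5,6,7,8-octahydronaphthalen-2-ol; 9 diiodomethane; 10 diethylzinc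
Product: 12 4α-(tert-butyldimethylsilyloxy)-9,14-cyclo-11,12,13,15-tetranoreudesman-8β-ol (cyclopropane C9–C10–C14 on the β face), via ethylzinc alkoxide 11 (not isolated)
Conditions: Et2Zn (3 equiv), CH2I2 (3 equiv), CH2Cl2, 0 → 25 °C; NH4Cl
Reagents that add atoms: diiodomethane (9), ICI
Why: Et2Zn first deprotonates the C8 hydroxyl to the ethylzinc alkoxide 11, and the iodomethylzinc carbenoid formed from further Et2Zn and CH2I2 is held on that oxygen and hands its CH2 to the neighbouring C9=C10 bond through a concerted butterfly-type transition state. The closest known reaction type is the hydroxyl-directed Simmons–Smith cyclopropanation (Furukawa variant) of cyclic allylic alcohols. The three-membered ring (C9, C10, C14) closes in one step by a suprafacial [2+1] methylene transfer that forms C9–C14 and C10–C14 together, not by a stepwise exo or endo cyclisation. Both new stereocentres, C9 and C10, are controlled by the C8 stereocentre, because the zinc-bound oxygen allows delivery only to its own (β) face and the addition is cis across the ring alkene. The step needs β-face selectivity so that C14 ends anti to C5–H, and this is secured by the pseudoaxial 8β-oxygen lying over the alkene, while the only other oxygen is silylated, equatorial and on the α side at C4, so it cannot bind zinc. The carbenoid should leave the silyl ether untouched, so chemoselectivity is not in question.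

**Step 7**
Reactants: 12 4α-(tert-butyldimethylsilyloxy)-9,14-cyclo-11,12,13,15-tetranoreudesman-8β-ol
Product: 13 4α-(tert-butyldimethylsilyloxy)-9,14-cyclo-11,12,13,15-tetranoreudesman-8-one
Conditions: Dess–Martin periodinane, pyridine, CH2Cl2, 0 → 25 °C
Reagents that add atoms: none
Why: Buffered Dess–Martin oxidation converts the acid-labile cyclopropyl carbinol into the cyclopropyl ketone without cyclopropylcarbinyl rearrangement and touches no stereocentre.

**Step 8**
Reactants: 13 4α-(tert-butyldimethylsilyloxy)-9,14-cyclo-11,12,13,15-tetranoreudesman-8-one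
Product: 15 4α-(tert-butyldimethylsilyloxy)-11,12,13,15-tetranoreudesman-8-one, via lithium enolate 14 (not isolated)
Conditions: Li, NH3(l)/THF, −78 °C; solid NH4Cl
Reagents that add atoms: none
Why: Dissolving-metal reductive cleavage of a conjugated cyclopropyl ketone, in which the ketyl breaks the cyclopropane bond that overlaps best with the carbonyl π system, the exocyclic C9–C14 bond; ammonia protonates C14 to the β angular methyl, the C8 enolate 14 is protonated on quench, and C10 keeps the configuration set in step 6, giving the trans ring fusion.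

**Step 9**
Reactants: 15 4α-(tert-butyldimethylsilyloxy)-11,12,13,15-tetranoreudesman-8-one
Product: 16 4α-(tert-butyldimethylsilyloxy)-8,8-ethylenedioxy-11,12,13,15-tetranoreudesmane
Conditions: (Me3SiOCH2)2, Me3SiOTf (cat.), CH2Cl2, −78 → −20 °C; pyridine quench
Reagents that add atoms: 1,2-bis(trimethylsilyloxy)ethane, C[Si](C)(C)OCCO[Si](C)(C)C
Why: Low-temperature ketalisation with the bis-silylated diol under silyl triflate catalysis masks the C8 ketone without cleaving the C4 silyl ether, so that the two carbonyl sites can later be handled separately.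

**Step 10**
Reactants: 16 4α-(tert-butyldimethylsilyloxy)-8,8-ethylenedioxy-11,12,13,15-tetranoreudesmane
Product: 17 8,8-ethylenedioxy-11,12,13,15-tetranoreudesman-4α-ol
Conditions: n-Bu4NF, THF, 25–40 °C
Reagents that add atoms: none
Why: Fluoride-mediated desilylation of a secondary silyl ether, to which the ketal is inert.

**Step 11**
Reactants: 17 8,8-ethylenedioxy-11,12,13,15-tetranoreudesman-4α-ol
Product: 18 8,8-ethylenedioxy-11,12,13,15-tetranoreudesman-4-one
Conditions: Dess–Martin periodinane, pyridine, CH2Cl2, 25 °C
Reagents that add atoms: none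
Why: Dess–Martin oxidation under buffered, non-enolising conditions gives the C4 ketone with the ketal and the trans ring fusion at C5 intact.

**Step 12**
Reactants: 18 8,8-ethylenedioxy-11,12,13,15-tetranoreudesman-4-one
Product: 20 8,8-ethylenedioxy-11,12,13,15-tetranoreudesm-3-en-4-yl trifluoromethanesulfonate, via potassium enolate 19 (not isolated)
Conditions: KN(SiMe3)2, THF, −78 °C; PhNTf2, −78 → 0 °C
Reagents that add atoms: N-phenylbis(trifluoromethanesulfonimide), O=S(=O)(N(c1ccccc1)S(=O)(=O)C(F)(F)F)C(F)(F)F
Why: Kinetic enolate formation and O-triflation, in which the hindered base should remove a C3 proton and not the C5 methine next to the quaternary C10, so the C3=C4 enol triflate forms and C5 is not epimerised.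

**Step 13**
Reactants: 20 8,8-ethylenedioxy-11,12,13,15-tetranoreudesm-3-en-4-yl trifluoromethanesulfonate
Product: 21 8,8-ethylenedioxy-11,12,13-trinoreudesm-3-ene
Conditions: MeMgBr, Fe(acac)3 (5 mol %), THF/NMP, −30 → 0 °C
Reagents that add atoms: methylmagnesium bromide, C[Mg]Br
Why: Iron-catalysed Kumada-type cross-coupling of an alkenyl triflate with a methyl Grignard reagent attaches C15 to C4 and leaves the alkene at C3=C4; the ketal is inert to the Grignard reagent.

**Step 14**
Reactants: 21 8,8-ethylenedioxy-11,12,13-trinoreudesm-3-ene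
Product: 22 11,12,13-trinoreudesm-3-en-8-one
Conditions: pyridinium p-toluenesulfonate, acetone/H2O, 50 °C
Reagents that add atoms: water, O
Why: Mild acid-catalysed ketal hydrolysis frees the C8 ketone under conditions too weak to move the trisubstituted C3=C4 alkene.

**Step 15**
Reactants: 22 11,12,13-trinoreudesm-3-en-8-one
Product: 24 11-hydroxyeudesm-3-en-8-one (drawn as the equatorial 7β epimer; either C7 epimer serves), via lithium enolate 23 (not isolated)
Conditions: LiN(i-Pr)2, THF, −78 °C; acetone, −78 °C; AcOH quench at −78 °C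
Reagents that add atoms: acetone, CC(C)=O
Why: Kinetic lithium enolate aldol addition, in which the amide base should deprotonate C7 and not the neopentyl C9 beside the quaternary C10 (the usual sense of enolisation for such trans-fused ketones); the C7 centre it creates is not controlled and is erased in step 16.

**Step 16**
Reactants: 24 11-hydroxyeudesm-3-en-8-one
Product: 26 eudesma-3,7(11)-dien-8-one, via tertiary mesylate 25 (not isolated)
Conditions: MsCl, Et3N, CH2Cl2, 0 °C; then DBU, 25 °C
Reagents that add atoms: none
Why: Mesylation of the tertiary aldol hydroxyl (sulfene pathway) and E1cB elimination, with DBU also equilibrating any isopropenyl isomer into the conjugated isopropylidene ketone.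

**Step 17**
Reactants: 26 eudesma-3,7(11)-dien-8-one
Product: 27 3α,4α-dihydroxyeudesm-7(11)-en-8-one
Conditions: OsO4 (2 mol %), NMO, acetone/H2O, 25 °C
Reagents that add atoms: osmium tetroxide (catalytic oxygen carrier), O=[Os](=O)(=O)=O; N-methylmorpholine N-oxide, C[N+]1([O-])CCOCC1; water, O
Why: Upjohn dihydroxylation, in which OsO4 should take the electron-rich trisubstituted C3=C4 alkene and not the tetrasubstituted conjugated C7=C11 alkene, and should add syn from the α face because the axial C14 methyl shields the β face, setting C3 (3α-OH) and C4 (4α-OH, 4β-CH3).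

**Step 18**
Reactants: 27 3α,4α-dihydroxyeudesm-7(11)-en-8-one
Product: 28 3α-angeloyloxy-4α-hydroxyeudesm-7(11)-en-8-one
Conditions: angelic acid, 2,4,6-trichlorobenzoyl chloride, Et3N, toluene, 25 °C; then 27, 80 °C
Reagents that add atoms: angelic acid, C/C=C(/C)C(=O)O
Why: Yamaguchi-type esterification through the mixed trichlorobenzoic anhydride without a nucleophilic catalyst, conditions under which hindered secondary alcohols are angeloylated without Z-to-E isomerisation to the tiglate, while the tertiary C4 hydroxyl should not react.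

**Step 19**
Reactants: 28 3α-angeloyloxy-4α-hydroxyeudesm-7(11)-en-8-one
Product: 29 4α-acetoxy-3α-angeloyloxyeudesm-7(11)-en-8-one
Conditions: Ac2O, DMAP, Et3N, CH2Cl2, 40 °C
Reagents that add atoms: acetic anhydride, CC(=O)OC(C)=O
Why: DMAP-catalysed acyl transfer acetylates the equatorial tertiary C4 hydroxyl; migration of the angelate from the secondary to the tertiary oxygen is uphill and not expected.

**Step 20**
Reactants: 29 4α-acetoxy-3α-angeloyloxyeudesm-7(11)-en-8-one
Product: 30 4α-acetoxy-3α-angeloyloxy-7α-hydroperoxyeudesm-11-en-8-one (CNP0360871.1)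
Conditions: O2, hν (visible), tetraphenylporphyrin (cat.), CH2Cl2, −20 °C
Reagents that add atoms: dioxygen, O=O
Why: Schenck ene reaction of singlet oxygen with a ring-locked s-cis isopropylidene ketone (the behaviour known for pulegone), in which oxygen bonds to C7 while a C11 methyl hydrogen is taken and the alkene moves to C11=C12; axial entry on the α face, anti to C14, leaves the isopropenyl group equatorial and sets C7, and the regioisomer from hydrogen abstraction at C6 would have to be separated.

**Compound list**
1 | 6-methoxy-1-tetralone | COc1ccc2c(c1)CCCC2=O | starting material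
2 | (R)-6-methoxy-1,2,3,4-tetrahydronaphthalen-1-ol | COc1ccc2c(c1)CCC[C@H]2O | intermediate
3 | lithium (R)-6-methoxy-1,2,3,4-tetrahydronaphthalen-1-olate | COc1ccc2c(c1)CCC[C@H]2[O-].[Li+] | intermediate (not isolated)
4 | (R)-6-methoxy-1,2,3,4,5,8-hexahydronaphthalen-1-ol | COC1=CCC2=C(C1)CCC[C@H]2O | intermediate
5 | (R)-5-hydroxy-3,4,5,6,7,8-hexahydronaphthalen-2(1H)-one (β,γ-unsaturated ketone) | O=C1CCC2=C(C1)CCC[C@H]2O | intermediate (not isolated)
6 | (4aR,5R)-5-hydroxy-4,4a,5,6,7,8-hexahydronaphthalen-2(3H)-one (4α-OH, 5α-H) | O=C1CC[C@H]2[C@H](O)CCCC2=C1 | intermediate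
7 | (4aR,5R)-5-(tert-butyldimethylsilyloxy)-4,4a,5,6,7,8-hexahydronaphthalen-2(3H)-one | O=C1CC[C@H]2[C@H](O[Si](C)(C)C(C)(C)C)CCCC2=C1 | intermediate
8 | (2S,4aR,5R)-5-(tert-butyldimethylsilyloxy)-2,3,4,4a,5,6,7,8-octahydronaphthalen-2-ol | O[C@H]1CC[C@H]2[C@H](O[Si](C)(C)C(C)(C)C)CCCC2=C1 | intermediate
9 | diiodomethane | ICI | starting material
10 | diethylzinc | CC[Zn]CC | starting material
11 | ethylzinc alkoxide of 8 | CC[Zn]O[C@H]1CC[C@H]2[C@H](O[Si](C)(C)C(C)(C)C)CCCC2=C1 | intermediate (not isolated)
12 | 4α-(tert-butyldimethylsilyloxy)-9,14-cyclo-11,12,13,15-tetranoreudesman-8β-ol | O[C@H]1CC[C@H]2[C@H](O[Si](C)(C)C(C)(C)C)CCC[C@@]23C[C@@H]13 | intermediate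
13 | 4α-(tert-butyldimethylsilyloxy)-9,14-cyclo-11,12,13,15-tetranoreudesman-8-one | O=C1CC[C@H]2[C@H](O[Si](C)(C)C(C)(C)C)CCC[C@@]23C[C@@H]13 | intermediate
14 | lithium C8=C9 enolate of 15 | [Li+].[O-]C=1CC[C@H]2[C@H](O[Si](C)(C)C(C)(C)C)CCC[C@]2(C)C=1 | intermediate (not isolated)
15 | 4α-(tert-butyldimethylsilyloxy)-11,12,13,15-tetranoreudesman-8-one | O=C1CC[C@H]2[C@H](O[Si](C)(C)C(C)(C)C)CCC[C@]2(C)C1 | intermediate
16 | 4α-(tert-butyldimethylsilyloxy)-8,8-ethylenedioxy-11,12,13,15-tetranoreudesmane | O1CCOC12CC[C@H]3[C@H](O[Si](C)(C)C(C)(C)C)CCC[C@]3(C)C2 | intermediate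
17 | 8,8-ethylenedioxy-11,12,13,15-tetranoreudesman-4α-ol | O1CCOC12CC[C@H]3[C@H](O)CCC[C@]3(C)C2 | intermediate
18 | 8,8-ethylenedioxy-11,12,13,15-tetranoreudesman-4-one | O1CCOC12CC[C@H]3C(=O)CCC[C@]3(C)C2 | intermediate
19 | potassium C3=C4 enolate of 18 | [K+].O1CCOC12CC[C@H]3C([O-])=CCC[C@]3(C)C2 | intermediate (not isolated)
20 | 8,8-ethylenedioxy-11,12,13,15-tetranoreudesm-3-en-4-yl trifluoromethanesulfonate | O1CCOC12CC[C@H]3C(OS(=O)(=O)C(F)(F)F)=CCC[C@]3(C)C2 | intermediate
21 | 8,8-ethylenedioxy-11,12,13-trinoreudesm-3-ene | O1CCOC12CC[C@H]3C(C)=CCC[C@]3(C)C2 | intermediate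
22 | 11,12,13-trinoreudesm-3-en-8-one | O=C1CC[C@H]2C(C)=CCC[C@]2(C)C1 | intermediate
23 | lithium C7=C8 enolate of 22 | [Li+].[O-]C1=CC[C@H]2C(C)=CCC[C@]2(C)C1 | intermediate (not isolated)
24 | 11-hydroxyeudesm-3-en-8-one (7β side chain drawn) | O=C1[C@@H](C(C)(C)O)C[C@H]2C(C)=CCC[C@]2(C)C1 | intermediate
25 | 11-methanesulfonyloxyeudesm-3-en-8-one | O=C1[C@@H](C(C)(C)OS(C)(=O)=O)C[C@H]2C(C)=CCC[C@]2(C)C1 | intermediate (not isolated)
26 | eudesma-3,7(11)-dien-8-one | CC(C)=C1C[C@H]2C(C)=CCC[C@]2(C)CC1=O | intermediate
27 | 3α,4α-dihydroxyeudesm-7(11)-en-8-one | CC(C)=C1C[C@H]2[C@](C)(O)[C@H](O)CC[C@]2(C)CC1=O | intermediate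
28 | 3α-angeloyloxy-4α-hydroxyeudesm-7(11)-en-8-one | CC(C)=C1C[C@H]2[C@](C)(O)[C@H](OC(=O)/C(C)=C\C)CC[C@]2(C)CC1=O | intermediate
29 | 4α-acetoxy-3α-angeloyloxyeudesm-7(11)-en-8-one | CC(C)=C1C[C@H]2[C@](C)(OC(C)=O)[C@H](OC(=O)/C(C)=C\C)CC[C@]2(C)CC1=O | intermediate
30 | 4α-acetoxy-3α-angeloyloxy-7α-hydroperoxyeudesm-11-en-8-one (CNP0360871.1) | C=C(C)[C@@]1(OO)C[C@@H]2[C@](C)(CC[C@@H](OC(=O)/C(C)=C\C)[C@@]2(C)OC(C)=O)CC1=O | target

**Totals**
Total step count: 20. Longest linear sequence: 20 steps (1 to 30).

**Three steps most likely to fail**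

1. Step 20. What may go wrong: hydrogen abstraction from the C6 methylene instead of a C11 methyl, which puts the oxygen on C11, or oxygen delivery to the β face. Fallback: this sets out from 29 and moves the oxygenation onto a silyl enol ether, where the nucleophilic carbon is C7 by construction. Soft enolisation (Me3SiOTf, Et3N, CH2Cl2, 0 °C) toward the C11 methyl groups should be preferred, because C9 is neopentyl and the cross-conjugated alternative suffers allylic strain. It should give the linear trimethylsilyl dienol ether F1. Sensitised photooxygenation (O2, hν, tetraphenylporphyrin, CH2Cl2, −78 °C) then follows the known course of silyl enol ethers: oxygen bonds to C7 from the axial α face and silicon moves from the enol oxygen to the peroxide, giving the α-trimethylsilylperoxy ketone F2. Brief methanolysis (MeOH, 0 °C) removes silicon and returns to the route at 30.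

2. Step 3. What may go wrong: too little thermodynamic bias between the two C5 epimers, so that the separation and recycling loop becomes inefficient. Fallback: this sets out from 4 and sets C5 by hydroxyl-directed hydrogenation instead of equilibration. Hydrolysis of the enol ether alone (oxalic acid, THF/H2O, 0 °C) lets the β,γ-unsaturated ketone 5 be isolated. Hydrogenation with [Ir(cod)(PCy3)(py)]PF6 and H2 in CH2Cl2 adds hydrogen to C5=C10 from the face of the C4 hydroxyl and gives the cis-fused hydroxy ketone F3, with C5–H cis to the C4 oxygen. Thermodynamic silylation (Me3SiCl, NaI, Et3N, MeCN), which for cis-fused ketones of this kind enolises toward the ring fusion, gives the bis-trimethylsilyl compound F4. Saegusa–Ito oxidation (Pd(OAc)2, MeCN) then restores C9=C10 and gives the silyl ether F5. Dilute aqueous HCl in the work-up cleaves the silyl ether and returns to the route at 6 as a single C5 epimer.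

3. Step 5. What may go wrong: poor facial selectivity in the hydride delivery, or competing conjugate reduction, so that the pseudoequatorial 8α-carbinol prevails and C14 would later be delivered to the wrong face. Fallback: this sets out from 7 and reaches the 8β-alcohol by inversion. Luche reduction (NaBH4, CeCl3·7H2O, MeOH, −78 → 0 °C) deliberately gives the pseudoequatorial 8α-alcohol F6 by axial attack. Mitsunobu inversion (4-nitrobenzoic acid, PPh3, diisopropyl azodicarboxylate, THF, 0 °C) gives the 8β-(4-nitrobenzoate) F7. Methanolysis (K2CO3, MeOH) returns to the route at 8.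

**Further compounds**
F1 | step 20 | 4α-acetoxy-3α-angeloyloxy-8-(trimethylsilyloxy)eudesma-7,11-diene | C=C(C)C=1C[C@H]2[C@](C)(OC(C)=O)[C@H](OC(=O)/C(C)=C\C)CC[C@]2(C)CC=1O[Si](C)(C)C
F2 | step 20 | 4α-acetoxy-3α-angeloyloxy-7α-(trimethylsilylperoxy)eudesm-11-en-8-one | C=C(C)[C@@]1(OO[Si](C)(C)C)C[C@@H]2[C@](C)(CC[C@@H](OC(=O)/C(C)=C\C)[C@@]2(C)OC(C)=O)CC1=O
F3 | step 3 | cis-fused 4α-hydroxy ketone (5α-H, 10α-H; 5-hydroxyoctahydronaphthalen-2(1H)-one) | O=C1CC[C@H]2[C@H](O)CCC[C@H]2C1
F4 | step 3 | bis(trimethylsilyl) compound of F3 (C8=C9 silyl enol ether, C4 silyl ether) | C[Si](C)(C)OC=1CC[C@H]2[C@H](O[Si](C)(C)C)CCC[C@H]2C=1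
F5 | step 3 | trimethylsilyl ether of 6 | O=C1CC[C@H]2[C@H](O[Si](C)(C)C)CCCC2=C1
F6 | step 5 | 8α epimer of 8 | O[C@@H]1CC[C@H]2[C@H](O[Si](C)(C)C(C)(C)C)CCCC2=C1
F7 | step 5 | 8β-(4-nitrobenzoate) of 8 | O=C(O[C@H]1CC[C@H]2[C@H](O[Si](C)(C)C(C)(C)C)CCCC2=C1)c1ccc(cc1)[N+](=O)[O-]
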